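**Strategy**

The plan rests on cutting two bonds of ring B, C5–C10 and C8–C9. This works because ring B bears substituents only at C8 (the exocyclic methylene, derived from an oxygen) and at C9 (the side chain, derived from a C11 ester) beside the quaternary C10, so C5–C8 can serve as a diene and C9=C10 as a dienophile, tied together by C1–C4 of ring A. A single thermal intramolecular [4+2] cycloaddition then builds both rings and the stereocentres C5, C8, C9 and C10. Its substrate is an open-chain triene: (E)-β-methyl enoate, three methylene groups, a quaternary C4 (methyl, tert-butyl ester) and an (E,E)-1-silyloxydiene.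

Key step: step 12

Assumption: toward diester 6, pig liver esterase is taken to show the enantiotopic preference known for 2-methyl-2-alkylmalonates with unbranched six- and seven-carbon chains and to give the (R)-half-ester 7; the configuration of 7 has to be confirmed before step 4, and the fallback to step 3 does not depend on it.

Remark: atom numbers follow labdane numbering (C19 = carboxyl carbon on C4, C20 = methyl on C10, C17 = exocyclic methylene carbon, C11–C16 = side chain).

**Route**

Step 1
Reactants: 1 5-chloropent-1-yne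
Product: 3 (E)-5-chloro-1-iodo-2-methylpent-1-ene, via alkenylalane 2 (not isolated)
Conditions: AlMe3, Cp2ZrCl2 (cat.), CH2Cl2, 0 °C → rt; then I2, THF, −30 → 0 °C
Reagents that add atoms: trimethylaluminium, C[Al](C)C; iodine, II
Why: Zirconium-catalysed methylalumination (Negishi carboalumination) adds methyl and aluminium syn across the terminal alkyne with methyl on the internal carbon, and iodinolysis with retention fixes the (E)-trisubstituted alkene that later becomes the dienophile, while the remote primary chloride is inert.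

Step 2
Reactants: 4 dimethyl methylmalonate; 3 (E)-5-chloro-1-iodo-2-methylpent-1-ene
Product: 6 dimethyl 2-[(4E)-5-iodo-4-methylpent-4-en-1-yl]-2-methylpropanedioate, via sodium enolate 5 (not isolated)
Conditions: NaH, DMF, 0 °C; then 3, 70 °C
Reagents that add atoms: none
Why: Malonate alkylation (SN2) of the sodium enolate at the primary chloride builds C3–C4, and the vinyl iodide does not react with the soft carbanion.

Step 3
Reactants: 6 dimethyl 2-[(4E)-5-iodo-4-methylpent-4-en-1-yl]-2-methylpropanedioate
Product: 7 (2R,6E)-7-iodo-2-(methoxycarbonyl)-2,6-dimethylhept-6-enoic acid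
Conditions: pig liver esterase, phosphate buffer pH 7.5/DMSO, rt, pH-stat (1 M NaOH); then 1 M HCl
Reagents that add atoms: water, O
Why: Enzymatic desymmetrisation (hydrolysis of one enantiotopic ester) should set the C4 quaternary stereocentre, because the hydrophobic chain is expected to bind like an n-hexyl group and no third ester is present to compete.

Step 4
Reactants: 7 (2R,6E)-7-iodo-2-(methoxycarbonyl)-2,6-dimethylhept-6-enoic acid
Product: 8 methyl (2R,6E)-2-(hydroxymethyl)-7-iodo-2,6-dimethylhept-6-enoate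
Conditions: BH3·SMe2, THF, 0 °C → rt; then H2O
Reagents that add atoms: none
Why: Chemoselective borane reduction of a carboxylic acid beside an ester turns the hydrolysed carboxyl into C5 (CH2OH) without touching the stereocentre, the ester or the electron-poor trisubstituted vinyl iodide.

Step 5
Reactants: 8 methyl (2R,6E)-2-(hydroxymethyl)-7-iodo-2,6-dimethylhept-6-enoate
Product: 9 (2R,6E)-2-(hydroxymethyl)-7-iodo-2,6-dimethylhept-6-enoic acid
Conditions: LiOH, THF/MeOH/H2O, 50 °C; then 1 M HCl
Reagents that add atoms: lithium hydroxide, [Li+].[OH-]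
Why: Saponification of the only ester in the molecule frees the future C19 carboxyl, and the vinyl iodide tolerates aqueous hydroxide.

Step 6
Reactants: 9 (2R,6E)-2-(hydroxymethyl)-7-iodo-2,6-dimethylhept-6-enoic acid
Product: 10 tert-butyl (2R,6E)-2-(hydroxymethyl)-7-iodo-2,6-dimethylhept-6-enoate
Conditions: O-tert-butyl-N,N′-diisopropylisourea, CH2Cl2, rt
Reagents that add atoms: O-tert-butyl-N,N′-diisopropylisourea, CC(C)N=C(OC(C)(C)C)NC(C)C
Why: Isourea-mediated O-alkylation of the carboxylic acid (tert-butyl transfer to the carboxylate after protonation of the isourea) does not require access to the hindered carbonyl carbon and leaves the neopentyl alcohol free.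

Step 7
Reactants: 10 tert-butyl (2R,6E)-2-(hydroxymethyl)-7-iodo-2,6-dimethylhept-6-enoate
Product: 11 1-tert-butyl 8-methyl (2R,6E)-2-(hydroxymethyl)-2,6-dimethyloct-6-enedioate
Conditions: CO (1 atm), Pd(PPh3)2Cl2 (cat.), Et3N, MeOH, 50 °C
Reagents that add atoms: carbon monoxide, [C-]#[O+]; methanol, CO
Why: Palladium-catalysed methoxycarbonylation of the vinyl iodide proceeds with retention of alkene geometry and so delivers the (E)-β-methyl enoate (C9=C10, C11) without any E/Z separation.

Step 8
Reactants: 11 1-tert-butyl 8-methyl (2R,6E)-2-(hydroxymethyl)-2,6-dimethyloct-6-enedioate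
Product: 12 1-tert-butyl 8-methyl (2R,6E)-2-formyl-2,6-dimethyloct-6-enedioate
Conditions: Dess–Martin periodinane, CH2Cl2, 0 °C → rt
Reagents that add atoms: none
Why: Dess–Martin oxidation of the primary alcohol gives the C5 aldehyde, which has no α-hydrogen and therefore cannot enolise or epimerise.

Step 9
Reactants: 12 1-tert-butyl 8-methyl (2R,6E)-2-formyl-2,6-dimethyloct-6-enedioate; 13 [2-(1,3-dioxolan-2-yl)ethyl]triphenylphosphonium bromide
Product: 15 1-tert-butyl 8-methyl (2R,6E)-2-[(1Z)-3-(1,3-dioxolan-2-yl)prop-1-en-1-yl]-2,6-dimethyloct-6-enedioate, via ylide 14 (not isolated)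
Conditions: 13, KN(SiMe3)2, THF, −78 → 0 °C; then 12, −78 °C → rt
Reagents that add atoms: none
Why: Wittig olefination with a non-stabilised ylide adds C6–C8 to the hindered but highly electrophilic aldehyde, and the alkene geometry is of no consequence because it is erased in steps 10 and 11.

Step 10
Reactants: 15 1-tert-butyl 8-methyl (2R,6E)-2-[(1Z)-3-(1,3-dioxolan-2-yl)prop-1-en-1-yl]-2,6-dimethyloct-6-enedioate
Product: 17 1-tert-butyl 8-methyl (2R,6E)-2,6-dimethyl-2-[(2E)-4-oxobut-2-en-1-yl]oct-6-enedioate, via β,γ-unsaturated aldehyde 16 (not isolated)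
Conditions: 2 M HCl, THF, rt; then DBU (cat.), CH2Cl2, rt
Reagents that add atoms: water, O
Why: Acid-catalysed acetal hydrolysis followed by base-catalysed conjugative isomerisation moves the double bond to C6=C7 and should give the thermodynamically preferred (E)-enal, whose only γ-hydrogens sit on C5.

Step 11
Reactants: 17 1-tert-butyl 8-methyl (2R,6E)-2,6-dimethyl-2-[(2E)-4-oxobut-2-en-1-yl]oct-6-enedioate
Product: 18 1-tert-butyl 8-methyl (2R,6E)-2-[(1E,3E)-4-[(tert-butyldimethylsilyl)oxy]buta-1,3-dien-1-yl]-2,6-dimethyloct-6-enedioate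
Conditions: TBSOTf, Et3N, Et2O, −78 → 0 °C
Reagents that add atoms: tert-butyldimethylsilyl trifluoromethanesulfonate, CC(C)(C)[Si](C)(C)OS(=O)(=O)C(F)(F)F
Why: Soft enolisation (O-silylation of the enal and γ-deprotonation at C5 by Et3N) gives the 1-silyloxy-1,3-diene regiospecifically, the s-trans enal leading to the (E)-enol ether and the bulky quaternary C4 enforcing E at C5=C6.

Step 12
Reactants: 18 1-tert-butyl 8-methyl (2R,6E)-2-[(1E,3E)-4-[(tert-butyldimethylsilyl)oxy]buta-1,3-dien-1-yl]-2,6-dimethyloct-6-enedioate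
Product: 19 trans-fused Diels–Alder adduct (C19 tert-butyl ester on C4; C11 methyl ester on C9; silyloxy group on C8; C6=C7)
Conditions: toluene (0.01 M), BHT (cat.), 160 °C, sealed tube
Reagents that add atoms: none
Why: Thermal intramolecular Diels–Alder reaction, a concerted asynchronous suprafacial [4+2] addition of the electron-rich (1E,3E)-1-silyloxydiene C5=C6–C7=C8 to the (E)-β-methyl enoate C9=C10 that forms C5–C10 and C8–C9; the closest known reaction type is the thermal cyclisation of terminally activated deca-2,8,10-trienoates to trans-fused octalins, including cases with a β-methyl dienophile. Ring B closes as the cyclohexene of the cycloaddition itself, and ring A closes in the same event through the C5–C10 bond with the tether C1–C4 folded as a chair (fused mode; the four-carbon tether allows only this regiochemistry). C9 and C10 are related by the (E)-dienophile geometry (C11 trans to C1 and hence cis to C20), C8 by the (E)-enol ether (silyloxy group cis to C11), and C5 relative to C10 by the ester-endo transition state, which gives the trans ring fusion. The absolute sense of all four centres follows from C4: in the chair-like tether the tert-butyl ester should take the pseudo-axial site syn to the incoming C20 methyl and the C4 methyl the equatorial site, because the alternative places two methyl groups 1,3-diaxial. The step therefore needs endo (trans-fusion) and diene-face selectivity, the first supported by pairing an oxygenated diene with the ester and the second by the C4 stereocentre, and neutral thermal conditions are chosen because the silyl dienol ether and the tert-butyl ester would not tolerate an aluminium Lewis acid.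

Step 13
Reactants: 19 trans-fused Diels–Alder adduct
Product: 20 C11 primary alcohol (CH2OH on C9; otherwise as 19)
Conditions: i-Bu2AlH, CH2Cl2, −78 → −20 °C; Rochelle salt work-up
Reagents that add atoms: none
Why: Hydride reduction takes the secondary methyl ester to the alcohol, while the tert-butyl ester on the quaternary, axial C4 is too shielded to react at low temperature.

Step 14
Reactants: 20 C11 primary alcohol
Product: 21 C11 aldehyde (CHO on C9; otherwise as 19)
Conditions: Dess–Martin periodinane, CH2Cl2, 0 °C → rt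
Reagents that add atoms: none
Why: Dess–Martin oxidation under near-neutral conditions gives the aldehyde without β-elimination of the C8 silyloxy group, and the equatorial aldehyde is already the stable C9 epimer.

Step 15
Reactants: 22 (S)-3-methyldihydrofuran-2(3H)-one
Product: 23 (2S)-4-hydroxy-2-methyl-1-(pyrrolidin-1-yl)butan-1-one
Conditions: pyrrolidine (neat), 60 °C
Reagents that add atoms: pyrrolidine, C1CCNC1
Why: Ring-opening aminolysis of the γ-lactone differentiates the two ends of the C12–C15 unit, and the α-stereocentre (future C13) is not acidic enough to epimerise under amine conditions.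

Step 16
Reactants: 23 (2S)-4-hydroxy-2-methyl-1-(pyrrolidin-1-yl)butan-1-one
Product: 24 (2S)-4-[(tert-butyldiphenylsilyl)oxy]-2-methyl-1-(pyrrolidin-1-yl)butan-1-one
Conditions: TBDPSCl, imidazole, DMF, rt
Reagents that add atoms: tert-butyl(chloro)diphenylsilane, CC(C)(C)[Si](Cl)(c1ccccc1)c1ccccc1
Why: Silyl ether formation protects C15–OH and blocks relactonisation.

Step 17
Reactants: 24 (2S)-4-[(tert-butyldiphenylsilyl)oxy]-2-methyl-1-(pyrrolidin-1-yl)butan-1-one
Product: 25 (2S)-4-[(tert-butyldiphenylsilyl)oxy]-2-methylbutan-1-ol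
Conditions: LiEt3BH, THF, 0 °C → rt
Reagents that add atoms: none
Why: Triethylborohydride reduces tertiary amides to primary alcohols with C–N cleavage, and the transient aldehyde is reduced at once so that the adjacent stereocentre is not epimerised.

Step 18
Reactants: 25 (2S)-4-[(tert-butyldiphenylsilyl)oxy]-2-methylbutan-1-ol
Product: 26 tert-butyl{[(3S)-4-iodo-3-methylbutyl]oxy}diphenylsilane
Conditions: I2, PPh3, imidazole, CH2Cl2, 0 °C → rt
Reagents that add atoms: iodine, II
Why: Appel-type iodination converts the primary alcohol into the iodide by SN2 at C12, one carbon away from the stereocentre.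

Step 19
Reactants: 26 tert-butyl{[(3S)-4-iodo-3-methylbutyl]oxy}diphenylsilane
Product: 27 {(2S)-4-[(tert-butyldiphenylsilyl)oxy]-2-methylbutyl}triphenylphosphonium iodide
Conditions: PPh3, MeCN, reflux
Reagents that add atoms: triphenylphosphine, c1ccc(cc1)P(c1ccccc1)c1ccccc1
Why: SN2 quaternisation of triphenylphosphine by the primary iodide gives the Wittig salt for C12–C15.

Step 20
Reactants: 21 C11 aldehyde; 27 {(2S)-4-[(tert-butyldiphenylsilyl)oxy]-2-methylbutyl}triphenylphosphonium iodide
Product: 29 tert-butyl (11Z)-8-[(tert-butyldimethylsilyl)oxy]-15-[(tert-butyldiphenylsilyl)oxy]-17-norlabda-6,11-dien-19-oate, via ylide 28 (not isolated)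
Conditions: 27, NaN(SiMe3)2, THF, −78 → 0 °C; then 21, −78 °C → rt
Reagents that add atoms: none
Why: Wittig olefination of the C11 aldehyde with the non-stabilised ylide forms C11=C12; C13 is β to phosphorus and is not deprotonated, and addition to the aldehyde at low temperature is expected to outrun deprotonation at the hindered C9.

Step 21
Reactants: 29 tert-butyl (11Z)-8-[(tert-butyldimethylsilyl)oxy]-15-[(tert-butyldiphenylsilyl)oxy]-17-norlabda-6,11-dien-19-oate
Product: 30 tert-butyl 8-[(tert-butyldimethylsilyl)oxy]-15-[(tert-butyldiphenylsilyl)oxy]-17-norlabdan-19-oate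
Conditions: H2 (1 atm), PtO2, EtOAc, rt
Reagents that add atoms: none
Why: Heterogeneous catalytic hydrogenation saturates C6=C7 and C11=C12 in one operation without creating a stereocentre, platinum being chosen to limit hydrogenolysis of the allylic C8–O bond.

Step 22
Reactants: 30 tert-butyl 8-[(tert-butyldimethylsilyl)oxy]-15-[(tert-butyldiphenylsilyl)oxy]-17-norlabdan-19-oate
Product: 31 tert-butyl 8,15-dihydroxy-17-norlabdan-19-oate
Conditions: Bu4NF, THF, 50 °C
Reagents that add atoms: none
Why: Fluoride-mediated desilylation removes both silyl ethers, and the hindered tert-butyl ester is stable to fluoride.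

Step 23
Reactants: 31 tert-butyl 8,15-dihydroxy-17-norlabdan-19-oate; 32 (R)-2-methylbutanoic acid
Product: 33 tert-butyl 8-hydroxy-15-{[(2R)-2-methylbutanoyl]oxy}-17-norlabdan-19-oate
Conditions: 32, i-PrN=C=N-i-Pr, DMAP (cat.), CH2Cl2, 0 °C
Reagents that add atoms: none
Why: Carbodiimide (Steglich) esterification acylates the primary C15–OH selectively, since the axial C8–OH is flanked by C9 and is 1,3-diaxial to C20, and the low temperature with catalytic DMAP protects the α-stereocentre of the acid.

Step 24
Reactants: 33 tert-butyl 8-hydroxy-15-{[(2R)-2-methylbutanoyl]oxy}-17-norlabdan-19-oate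
Product: 34 tert-butyl 15-{[(2R)-2-methylbutanoyl]oxy}-8-oxo-17-norlabdan-19-oate
Conditions: Dess–Martin periodinane, CH2Cl2, rt
Reagents that add atoms: none
Why: Dess–Martin oxidation of the axial secondary alcohol gives the C8 ketone, and C9 keeps its equatorial side chain, which is the thermodynamic arrangement.

Step 25
Reactants: 34 tert-butyl 15-{[(2R)-2-methylbutanoyl]oxy}-8-oxo-17-norlabdan-19-oate
Product: 35 tert-butyl 15-{[(2R)-2-methylbutanoyl]oxy}labd-8(17)-en-19-oate
Conditions: Zn, CH2Br2, TiCl4, THF, −40 → 5 °C (reagent aged); then 34, CH2Cl2, 0 °C → rt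
Reagents that add atoms: dibromomethane, BrCBr
Why: Lombardo–Takai methylenation converts hindered, enolisable ketones into methylene compounds under non-basic conditions and leaves esters alone, so neither C9 nor the α-centre of the 2-methylbutanoate should epimerise.

Step 26
Reactants: 35 tert-butyl 15-{[(2R)-2-methylbutanoyl]oxy}labd-8(17)-en-19-oate
Product: 37 (4R,5S,9R,10S,13R)-15-{[(2R)-2-methylbutanoyl]oxy}labd-8(17)-en-19-oic acid, via trimethylsilyl ester 36 (not isolated)
Conditions: TMSOTf, 2,6-lutidine, CH2Cl2, 0 °C → rt; then aq. citric acid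
Reagents that add atoms: none
Why: Silyl triflate-mediated cleavage of the tert-butyl ester (O-silylation and loss of the tert-butyl group as an alkene, buffered by 2,6-lutidine) avoids the protic acid that could move the exocyclic C8=C17 double bond into the ring, and the silyl ester is hydrolysed on work-up while the secondary-alkyl ester is untouched.

**Compound list**

1 | 5-chloropent-1-yne | C#CCCCCl | starting material
2 | (E)-(5-chloro-2-methylpent-1-en-1-yl)dimethylalane | ClCCC/C(C)=C/[Al](C)C | intermediate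
3 | (E)-5-chloro-1-iodo-2-methylpent-1-ene | ClCCC/C(C)=C/I | intermediate
4 | dimethyl methylmalonate | COC(=O)C(C)C(=O)OC | starting material
5 | sodium enolate of dimethyl methylmalonate | [Na+].COC(=O)C(C)=C([O-])OC | intermediate
6 | dimethyl 2-[(4E)-5-iodo-4-methylpent-4-en-1-yl]-2-methylpropanedioate | COC(=O)C(C)(CCC/C(C)=C/I)C(=O)OC | intermediate
7 | (2R,6E)-7-iodo-2-(methoxycarbonyl)-2,6-dimethylhept-6-enoic acid | I/C=C(C)/CCC[C@@](C(=O)O)(C)C(=O)OC | intermediate
8 | methyl (2R,6E)-2-(hydroxymethyl)-7-iodo-2,6-dimethylhept-6-enoate | I/C=C(C)/CCC[C@@](CO)(C)C(=O)OC | intermediate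
9 | (2R,6E)-2-(hydroxymethyl)-7-iodo-2,6-dimethylhept-6-enoic acid | I/C=C(C)/CCC[C@@](CO)(C)C(=O)O | intermediate
10 | tert-butyl (2R,6E)-2-(hydroxymethyl)-7-iodo-2,6-dimethylhept-6-enoate | I/C=C(C)/CCC[C@@](CO)(C)C(=O)OC(C)(C)C | intermediate
11 | 1-tert-butyl 8-methyl (2R,6E)-2-(hydroxymethyl)-2,6-dimethyloct-6-enedioate | COC(=O)/C=C(\C)CCC[C@@](CO)(C)C(=O)OC(C)(C)C | intermediate
12 | 1-tert-butyl 8-methyl (2R,6E)-2-formyl-2,6-dimethyloct-6-enedioate | COC(=O)/C=C(\C)CCC[C@@](C=O)(C)C(=O)OC(C)(C)C | intermediate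
13 | [2-(1,3-dioxolan-2-yl)ethyl]triphenylphosphonium bromide | C1COC(O1)CC[P+](c1ccccc1)(c1ccccc1)c1ccccc1.[Br-] | starting material
14 | [2-(1,3-dioxolan-2-yl)ethylidene]triphenylphosphorane | C1COC(O1)CC=P(c1ccccc1)(c1ccccc1)c1ccccc1 | intermediate
15 | 1-tert-butyl 8-methyl (2R,6E)-2-[(1Z)-3-(1,3-dioxolan-2-yl)prop-1-en-1-yl]-2,6-dimethyloct-6-enedioate | COC(=O)/C=C(\C)CCC[C@@](/C=C\CC1OCCO1)(C)C(=O)OC(C)(C)C | intermediate
16 | 1-tert-butyl 8-methyl (2R,6E)-2,6-dimethyl-2-[(1Z)-4-oxobut-1-en-1-yl]oct-6-enedioate | COC(=O)/C=C(\C)CCC[C@@](/C=C\CC=O)(C)C(=O)OC(C)(C)C | intermediate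
17 | 1-tert-butyl 8-methyl (2R,6E)-2,6-dimethyl-2-[(2E)-4-oxobut-2-en-1-yl]oct-6-enedioate | COC(=O)/C=C(\C)CCC[C@@](C/C=C/C=O)(C)C(=O)OC(C)(C)C | intermediate
18 | 1-tert-butyl 8-methyl (2R,6E)-2-[(1E,3E)-4-[(tert-butyldimethylsilyl)oxy]buta-1,3-dien-1-yl]-2,6-dimethyloct-6-enedioate (cycloaddition precursor) | COC(=O)/C=C(\C)CCC[C@@](/C=C/C=C/O[Si](C)(C)C(C)(C)C)(C)C(=O)OC(C)(C)C | intermediate
19 | trans-fused Diels–Alder adduct: Δ6-octalin with tert-butyl ester (C19) and methyl on C4, methyl on C10 (C20), methyl ester (C11) on C9, tert-butyldimethylsilyloxy on C8; C19, C20, C11 and the silyloxy group on one face, H5, H8 and H9 on the other; C4, C5, C9, C10 as in the target | CC(C)(C)[Si](C)(C)O[C@@H]1C=C[C@H]2[C@@](C)(CCC[C@@]2(C)C(=O)OC(C)(C)C)[C@@H]1C(=O)OC | intermediate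
20 | C11 primary alcohol: as 19 with CH2OH on C9 | CC(C)(C)[Si](C)(C)O[C@@H]1C=C[C@H]2[C@@](C)(CCC[C@@]2(C)C(=O)OC(C)(C)C)[C@@H]1CO | intermediate
21 | C11 aldehyde: as 19 with CHO on C9 | CC(C)(C)[Si](C)(C)O[C@@H]1C=C[C@H]2[C@@](C)(CCC[C@@]2(C)C(=O)OC(C)(C)C)[C@@H]1C=O | intermediate
22 | (S)-3-methyldihydrofuran-2(3H)-one | C[C@H]1CCOC1=O | starting material
23 | (2S)-4-hydroxy-2-methyl-1-(pyrrolidin-1-yl)butan-1-one | C[C@@H](CCO)C(=O)N1CCCC1 | intermediate
24 | (2S)-4-[(tert-butyldiphenylsilyl)oxy]-2-methyl-1-(pyrrolidin-1-yl)butan-1-one | C[C@@H](CCO[Si](c1ccccc1)(c1ccccc1)C(C)(C)C)C(=O)N1CCCC1 | intermediate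
25 | (2S)-4-[(tert-butyldiphenylsilyl)oxy]-2-methylbutan-1-ol | C[C@@H](CCO[Si](c1ccccc1)(c1ccccc1)C(C)(C)C)CO | intermediate
26 | tert-butyl{[(3S)-4-iodo-3-methylbutyl]oxy}diphenylsilane | C[C@@H](CCO[Si](c1ccccc1)(c1ccccc1)C(C)(C)C)CI | intermediate
27 | {(2S)-4-[(tert-butyldiphenylsilyl)oxy]-2-methylbutyl}triphenylphosphonium iodide | C[C@@H](CCO[Si](c1ccccc1)(c1ccccc1)C(C)(C)C)C[P+](c1ccccc1)(c1ccccc1)c1ccccc1.[I-] | intermediate
28 | {(2S)-4-[(tert-butyldiphenylsilyl)oxy]-2-methylbutylidene}triphenylphosphorane | C[C@@H](CCO[Si](c1ccccc1)(c1ccccc1)C(C)(C)C)C=P(c1ccccc1)(c1ccccc1)c1ccccc1 | intermediate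
29 | tert-butyl (11Z)-8-[(tert-butyldimethylsilyl)oxy]-15-[(tert-butyldiphenylsilyl)oxy]-17-norlabda-6,11-dien-19-oate (8-O on the face of C20; C13 as in the target) | CC(C)(C)[Si](C)(C)O[C@@H]1C=C[C@H]2[C@@](C)(CCC[C@@]2(C)C(=O)OC(C)(C)C)[C@@H]1/C=C\[C@@H](C)CCO[Si](c1ccccc1)(c1ccccc1)C(C)(C)C | intermediate
30 | tert-butyl 8-[(tert-butyldimethylsilyl)oxy]-15-[(tert-butyldiphenylsilyl)oxy]-17-norlabdan-19-oate | CC(C)(C)[Si](C)(C)O[C@@H]1CC[C@H]2[C@@](C)(CCC[C@@]2(C)C(=O)OC(C)(C)C)[C@@H]1CC[C@@H](C)CCO[Si](c1ccccc1)(c1ccccc1)C(C)(C)C | intermediate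
31 | tert-butyl 8,15-dihydroxy-17-norlabdan-19-oate | O[C@@H]1CC[C@H]2[C@@](C)(CCC[C@@]2(C)C(=O)OC(C)(C)C)[C@@H]1CC[C@@H](C)CCO | intermediate
32 | (R)-2-methylbutanoic acid | CC[C@@H](C)C(=O)O | starting material
33 | tert-butyl 8-hydroxy-15-{[(2R)-2-methylbutanoyl]oxy}-17-norlabdan-19-oate | O[C@@H]1CC[C@H]2[C@@](C)(CCC[C@@]2(C)C(=O)OC(C)(C)C)[C@@H]1CC[C@@H](C)CCOC(=O)[C@H](C)CC | intermediate
34 | tert-butyl 15-{[(2R)-2-methylbutanoyl]oxy}-8-oxo-17-norlabdan-19-oate | O=C1CC[C@H]2[C@@](C)(CCC[C@@]2(C)C(=O)OC(C)(C)C)[C@@H]1CC[C@@H](C)CCOC(=O)[C@H](C)CC | intermediate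
35 | tert-butyl 15-{[(2R)-2-methylbutanoyl]oxy}labd-8(17)-en-19-oate | C=C1CC[C@H]2[C@@](C)(CCC[C@@]2(C)C(=O)OC(C)(C)C)[C@@H]1CC[C@@H](C)CCOC(=O)[C@H](C)CC | intermediate
36 | trimethylsilyl 15-{[(2R)-2-methylbutanoyl]oxy}labd-8(17)-en-19-oate | C=C1CC[C@H]2[C@@](C)(CCC[C@@]2(C)C(=O)O[Si](C)(C)C)[C@@H]1CC[C@@H](C)CCOC(=O)[C@H](C)CC | intermediate
37 | (4R,5S,9R,10S,13R)-15-{[(2R)-2-methylbutanoyl]oxy}labd-8(17)-en-19-oic acid (CNP0109063.1) | C=C1CC[C@H]2[C@@](C)(CCC[C@@]2(C)C(=O)O)[C@@H]1CC[C@@H](C)CCOC(=O)[C@H](C)CC | target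

**Step count**

Total: 26 steps. Longest linear sequence: 21 steps (steps 1–14 and 20–26); the side-chain branch is steps 15–19.

**Steps most likely to fail**

Step 12 (key step). The cycloaddition may pass partly through the ester-exo, cis-fused transition state or add to the other diene face, and the silyl dienol ether may decompose at the temperature that the trisubstituted ester dienophile needs. The fallback uses a more reactive aldehyde dienophile. It sets out from 18: the methyl enoate alone is reduced with i-Bu2AlH (CH2Cl2, −78 °C; the hindered tert-butyl ester and the silyl dienol ether should remain) to the allylic trienol F1, which MnO2 (CH2Cl2, rt) oxidises to the trienal F2. The enal should cyclise well below the temperature of step 12 (toluene, about 80–110 °C) with a stronger endo preference and gives aldehyde 21 directly. The route is rejoined at 21, and steps 13 and 14 are then not needed.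

Step 3. The enzyme may discriminate the two ester groups incompletely, or in the opposite sense. The fallback is a classical resolution in which both antipodes are used. It sets out from 6: one ester is saponified with one equivalent of KOH in methanol to the racemic half-ester F3. Crystallisation with 1-phenylethylamine (whichever enantiomer gives the less soluble salt with the (R)-acid) gives the salt F4, from which aqueous acid liberates 7. The (S)-half-ester F5 recovered from the mother liquor is not discarded: LiBH4 (THF) reduces its methyl ester and leaves the carboxylate, which gives the hydroxy acid 9 directly. The route is rejoined at 7 and at 9.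

Step 20. The basic ylide may deprotonate C9 of the hindered aldehyde instead of adding to it, which would lead to β-elimination of the C8 silyloxy group (anti to H9) or to incomplete conversion. The fallback replaces the olefination by a copper-catalysed alkyl–alkyl coupling. It sets out from alcohol 20 and iodide 26: Tf2O and pyridine (CH2Cl2, −20 °C) convert 20 into the primary triflate F6, and Mg (THF) converts 26 into the Grignard reagent F7. Coupling of F6 with F7 under Li2CuCl4 catalysis (THF, −20 → 0 °C) forms C11–C12 directly and gives the Δ6 compound F8, which is hydrogenated (H2, PtO2, EtOAc) to 30. The route is rejoined at 30, and steps 14, 19 and 20 are then not needed.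

**Further compounds**

F1 | step 12 | tert-butyl (2R,6E)-2-[(1E,3E)-4-[(tert-butyldimethylsilyl)oxy]buta-1,3-dien-1-yl]-8-hydroxy-2,6-dimethyloct-6-enoate | OC/C=C(\C)CCC[C@@](/C=C/C=C/O[Si](C)(C)C(C)(C)C)(C)C(=O)OC(C)(C)C
F2 | step 12 | tert-butyl (2R,6E)-2-[(1E,3E)-4-[(tert-butyldimethylsilyl)oxy]buta-1,3-dien-1-yl]-2,6-dimethyl-8-oxooct-6-enoate | O=C/C=C(\C)CCC[C@@](/C=C/C=C/O[Si](C)(C)C(C)(C)C)(C)C(=O)OC(C)(C)C
F3 | step 3 | racemic (6E)-7-iodo-2-(methoxycarbonyl)-2,6-dimethylhept-6-enoic acid | OC(=O)C(C)(CCC/C(C)=C/I)C(=O)OC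
F4 | step 3 | 1-phenylethylammonium (2R,6E)-7-iodo-2-(methoxycarbonyl)-2,6-dimethylhept-6-enoate (amine stereochemistry not shown) | I/C=C(C)/CCC[C@@](C(=O)[O-])(C)C(=O)OC.CC([NH3+])c1ccccc1
F5 | step 3 | (2S,6E)-7-iodo-2-(methoxycarbonyl)-2,6-dimethylhept-6-enoic acid | I/C=C(C)/CCC[C@](C(=O)O)(C)C(=O)OC
F6 | step 20 | C11 triflate: as 20 with CH2OSO2CF3 on C9 | CC(C)(C)[Si](C)(C)O[C@@H]1C=C[C@H]2[C@@](C)(CCC[C@@]2(C)C(=O)OC(C)(C)C)[C@@H]1COS(=O)(=O)C(F)(F)F
F7 | step 20 | {(2S)-4-[(tert-butyldiphenylsilyl)oxy]-2-methylbutyl}magnesium iodide | C[C@@H](CCO[Si](c1ccccc1)(c1ccccc1)C(C)(C)C)C[Mg]I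
F8 | step 20 | tert-butyl 8-[(tert-butyldimethylsilyl)oxy]-15-[(tert-butyldiphenylsilyl)oxy]-17-norlabd-6-en-19-oate | CC(C)(C)[Si](C)(C)O[C@@H]1C=C[C@H]2[C@@](C)(CCC[C@@]2(C)C(=O)OC(C)(C)C)[C@@H]1CC[C@@H](C)CCO[Si](c1ccccc1)(c1ccccc1)C(C)(C)C
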